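**Retrosynthetic overview**
1. Target 26 ⇐ aldehyde 23 (Takai olefination, then Sonogashira coupling for the E-enyne) ⇐ anti-diol 20, whose two hydroxyls become the C10 and C12 bromides by double SN2 inversion.
2. Oxocane (O, C7, C8, C9, C10, C11, C12, C13), closed second: ring-closing metathesis makes C10=C11 from a silyl enol ether and an allylic alcohol (17 → 19); the C7–O–C13 ether comes from SN2 of the C7 alkoxide on triflate 11, and C12 from a chelation-controlled vinyl addition.
3. Tetrahydrofuran (O, C6, C7, C8, C9), closed first through the O–C6 bond, together with a temporary γ-lactone (C4(=O)–O–C7), by palladium-catalysed oxycarbonylation of (3S,5S)-hepta-1,6-diene-3,5-diol 4 with CO (4 → 7).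
4. Enabling feature: in the target's tetrahydrofuran the C7–O bond is cis to the C6–C5 bond (room for a cis-fused lactone to C4), and O–C7/O–C9 form an anti-1,3-diol flanked by C6 and C10; C5–C10 is therefore a hidden C2-symmetric dienediol in which either hydroxyl/vinyl pairing gives the same product.
5. Ring order: tetrahydrofuran plus sacrificial lactone (step 4), lactone opened (step 5), oxocane (step 13).

Key step: step 4

Remark: C1–C15 denote the carbon chain of the target from the alkyne terminus (the five-membered ring oxygen joins C6 and C9, the eight-membered ring oxygen joins C7 and C13); compounds 1 and 10 are taken as catalogue chemicals.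

**Step 1**
Reactants: 1 1,5-dichloropentane-2,4-dione
Product: 2 (2S,4S)-1,5-dichloropentane-2,4-diol
Conditions: H2 (80 atm), RuCl2[(R)-BINAP] (0.5 mol%), MeOH, 60 °C
Reagents that add atoms: none
Why: Noyori asymmetric hydrogenation of a 1,3-diketone, in which the BINAP–ruthenium catalyst (the ligand antipode that delivers the 2S,4S diol) sets both carbinol centers, the later C7 and C9, under catalyst control.

**Step 2**
Reactants: 2 (2S,4S)-1,5-dichloropentane-2,4-diol
Product: 3 (2S,4S)-1,2:4,5-diepoxypentane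
Conditions: KOH (powdered), Et2O, rt
Reagents that add atoms: none
Why: Twofold intramolecular Williamson closure of the chlorohydrins, in which no bond to a stereocenter is broken.

**Step 3**
Reactants: 3 (2S,4S)-1,2:4,5-diepoxypentane
Product: 4 (3S,5S)-hepta-1,6-diene-3,5-diol
Conditions: Me3S+ I−, n-BuLi, THF, −10 °C to rt
Reagents that add atoms: trimethylsulfonium iodide, C[S+](C)C.[I-]
Why: The sulfonium ylide (Corey–Chaykovsky reagent, in excess) opens each epoxide at its CH2 carbon and the resulting oxido sulfonium salt eliminates Me2S, a one-carbon homologation of an epoxide to an allylic alcohol that leaves both carbinol centers untouched.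

**Step 4**
Reactants: 4 (3S,5S)-hepta-1,6-diene-3,5-diol
Product: 7 (3aS,5S,6aS)-5-vinyltetrahydrofuro[3,2-b]furan-2(3H)-one, via alkylpalladium chloride 5 (not isolated), via acylpalladium chloride 6 (not isolated)
Conditions: PdCl2 (10 mol%), CuCl2 (3 equiv), NaOAc (3 equiv), CO (1 atm), AcOH, rt
Reagents that add atoms: carbon monoxide, [C-]#[O+]
Why: PdCl2 binds the C5=C6 vinyl group and its allylic C7 hydroxyl, the C9 hydroxyl adds to the activated alkene at C6 and so closes the tetrahydrofuran by forming the O–C6 bond (5), CO inserts into the C5–Pd bond (6), and the acylpalladium is captured by the C7 hydroxyl to close the γ-lactone and release zerovalent palladium, which CuCl2 returns to divalent palladium. The closest known reaction type is the palladium-catalysed intramolecular alkoxycarbonylation (oxycarbonylation) of 4-pentene-1,3-diols to cis-fused tetrahydrofuro[3,2-b]furan-2-ones. The tetrahydrofuran closes by 5-exo-trig oxypalladation and the lactone by five-membered acyl transfer to the neighbouring hydroxyl. The new stereocenter C6 is set cis to the C7–O bond, because the allylic hydroxyl holds palladium on its own face of the alkene and only this geometry lets the acyl group lactonise, while C7 and C9 come unchanged from the anti-diol, which places the C9 vinyl group on the same face. The step needs 5-exo rather than 6-endo attack, which is the normal preference of this reaction, and a choice between two hydroxyls and two vinyl groups, which vanishes because 4 is C2-symmetric and both pairings give 7. In one operation a seven-carbon diol with two stereocenters thus becomes a bicycle carrying the O–C6 bond, the all-cis C6/C7/C9 pattern of the target, the C5–C4 bond at the acid oxidation level and two chemically distinct ends.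

**Step 5**
Reactants: 7 (3aS,5S,6aS)-5-vinyltetrahydrofuro[3,2-b]furan-2(3H)-one
Product: 8 (2S,3S,5S)-2-(2-hydroxyethyl)-5-vinyloxolan-3-ol
Conditions: LiAlH4, THF, 0 °C
Reagents that add atoms: none
Why: Hydride reduction of the lactone to the 1,4-diol removes the temporary ring and frees the C7 hydroxyl without touching a stereocenter.

**Step 6**
Reactants: 8 (2S,3S,5S)-2-(2-hydroxyethyl)-5-vinyloxolan-3-ol
Product: 9 (2S,3S,5S)-2-{2-[tert-butyl(diphenyl)silyl]oxyethyl}-5-vinyloxolan-3-ol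
Conditions: TBDPSCl, imidazole, CH2Cl2, 0 °C
Reagents that add atoms: tert-butyl(chloro)diphenylsilane, CC(C)(C)[Si](Cl)(c1ccccc1)c1ccccc1
Why: Selective silylation of the primary hydroxyl over the hindered secondary one with a bulky silyl chloride.

**Step 7**
Reactants: 10 methyl (2S)-2-hydroxybutanoate
Product: 11 methyl (2S)-2-(trifluoromethylsulfonyloxy)butanoate
Conditions: Tf2O, 2,6-lutidine, CH2Cl2, −78 °C
Reagents that add atoms: trifluoromethanesulfonic anhydride, O=S(=O)(OS(=O)(=O)C(F)(F)F)C(F)(F)F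
Why: O-Sulfonylation of the α-hydroxy ester with retention gives an electrophile that undergoes clean SN2 displacement.

**Step 8**
Reactants: 9 (2S,3S,5S)-2-{2-[tert-butyl(diphenyl)silyl]oxyethyl}-5-vinyloxolan-3-ol; 11 methyl (2S)-2-(trifluoromethylsulfonyloxy)butanoate
Product: 13 methyl (2R)-2-{[(2S,3S,5S)-2-{2-[tert-butyl(diphenyl)silyl]oxyethyl}-5-vinyloxolan-3-yl]oxy}butanoate, via sodium alkoxide 12 (not isolated)
Conditions: NaH, THF, 0 °C; then 11, −20 °C to rt
Reagents that add atoms: none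
Why: Williamson etherification in which the C7 alkoxide displaces the α-triflyloxy ester by SN2 with inversion, forming the C7–O–C13 ether and setting C13 as R.

**Step 9**
Reactants: 13 methyl (2R)-2-{[(2S,3S,5S)-2-{2-[tert-butyl(diphenyl)silyl]oxyethyl}-5-vinyloxolan-3-yl]oxy}butanoate
Product: 14 methyl (2R)-2-{[(2S,3S,5S)-5-acetyl-2-{2-[tert-butyl(diphenyl)silyl]oxyethyl}oxolan-3-yl]oxy}butanoate
Conditions: PdCl2 (10 mol%), CuCl, O2 (1 atm), DMF/H2O 7:1, rt
Reagents that add atoms: water, O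
Why: Tsuji–Wacker oxidation of the terminal vinyl group (Markovnikov hydroxypalladation, then β-hydride elimination) should give the methyl ketone at C10 without touching a stereocenter.

**Step 10**
Reactants: 14 methyl (2R)-2-{[(2S,3S,5S)-5-acetyl-2-{2-[tert-butyl(diphenyl)silyl]oxyethyl}oxolan-3-yl]oxy}butanoate
Product: 15 methyl (2R)-2-{[(2S,3S,5S)-5-{1-[tert-butyl(dimethyl)silyl]oxyvinyl}-2-{2-[tert-butyl(diphenyl)silyl]oxyethyl}oxolan-3-yl]oxy}butanoate
Conditions: TBSOTf, Et3N, CH2Cl2, −78 to 0 °C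
Reagents that add atoms: tert-butyldimethylsilyl trifluoromethanesulfonate, CC(C)(C)[Si](C)(C)OS(=O)(=O)C(F)(F)F
Why: Soft enolisation with silyl triflate and amine silylates the ketone on its methyl side (the other α-carbon is the hindered ring CH bearing oxygen) and leaves the ester untouched.

**Step 11**
Reactants: 15 methyl (2R)-2-{[(2S,3S,5S)-5-{1-[tert-butyl(dimethyl)silyl]oxyvinyl}-2-{2-[tert-butyl(diphenyl)silyl]oxyethyl}oxolan-3-yl]oxy}butanoate
Product: 16 (2R)-2-{[(2S,3S,5S)-5-{1-[tert-butyl(dimethyl)silyl]oxyvinyl}-2-{2-[tert-butyl(diphenyl)silyl]oxyethyl}oxolan-3-yl]oxy}butanal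
Conditions: i-Bu2AlH (1.1 equiv), CH2Cl2, −78 °C
Reagents that add atoms: none
Why: Partial reduction of the α-alkoxy methyl ester at low temperature stops at the chelated aluminium hemiacetal and should give the aldehyde without epimerisation at C13.

**Step 12**
Reactants: 16 (2R)-2-{[(2S,3S,5S)-5-{1-[tert-butyl(dimethyl)silyl]oxyvinyl}-2-{2-[tert-butyl(diphenyl)silyl]oxyethyl}oxolan-3-yl]oxy}butanal
Product: 17 (3R,4R)-4-{[(2S,3S,5S)-5-{1-[tert-butyl(dimethyl)silyl]oxyvinyl}-2-{2-[tert-butyl(diphenyl)silyl]oxyethyl}oxolan-3-yl]oxy}hex-1-en-3-ol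
Conditions: MgBr2·OEt2, CH2Cl2, −78 °C; then CH2=CHMgBr
Reagents that add atoms: vinylmagnesium bromide, C=C[Mg]Br
Why: Chelation-controlled Grignard addition (Cram chelate model), in which magnesium bridges the aldehyde and ether oxygens and the vinyl group adds from the face of the C13 hydrogen, setting C12 as R, syn to the C13 oxygen.

**Step 13**
Reactants: 17 (3R,4R)-4-{[(2S,3S,5S)-5-{1-[tert-butyl(dimethyl)silyl]oxyvinyl}-2-{2-[tert-butyl(diphenyl)silyl]oxyethyl}oxolan-3-yl]oxy}hex-1-en-3-ol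
Product: 19 (1S,3R,4R,7S,9S)-9-{2-[tert-butyl(diphenyl)silyl]oxyethyl}-3-ethyl-4-hydroxy-2,8-dioxabicyclo[5.2.1]decan-6-one, via cyclic silyl enol ether 18 (not isolated)
Conditions: second-generation Grubbs catalyst (10 mol%), toluene (2 mM), 80 °C; then Bu4NF, AcOH, THF, −20 °C
Reagents that add atoms: none
Why: Ring-closing metathesis between the allylic-alcohol vinyl group and the silyl enol ether, whose arms are held cis on the tetrahydrofuran, closes the oxocane at C10=C11, and buffered fluoride then unmasks the C10 ketone with no change at any stereocenter.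

**Step 14**
Reactants: 19 (1S,3R,4R,7S,9S)-9-{2-[tert-butyl(diphenyl)silyl]oxyethyl}-3-ethyl-4-hydroxy-2,8-dioxabicyclo[5.2.1]decan-6-one
Product: 20 (1S,3R,4R,6R,7S,9S)-9-{2-[tert-butyl(diphenyl)silyl]oxyethyl}-3-ethyl-2,8-dioxabicyclo[5.2.1]decane-4,6-diol
Conditions: Me4NBH(OAc)3, MeCN/AcOH, −30 °C
Reagents that add atoms: none
Why: Evans–Saksena reduction, in which the C12 hydroxyl binds the acetoxyborohydride and delivers hydride to C10 from its own side, which is also the open face of the bicycle, giving the 1,3-anti diol with C10 as R.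

**Step 15**
Reactants: 20 (1S,3R,4R,6R,7S,9S)-9-{2-[tert-butyl(diphenyl)silyl]oxyethyl}-3-ethyl-2,8-dioxabicyclo[5.2.1]decane-4,6-diol
Product: 21 (1S,3R,4S,6S,7S,9S)-4,6-dibromo-9-{2-[tert-butyl(diphenyl)silyl]oxyethyl}-3-ethyl-2,8-dioxabicyclo[5.2.1]decane
Conditions: CBr4, P(n-C8H17)3, toluene, 70 °C
Reagents that add atoms: carbon tetrabromide, BrC(Br)(Br)Br
Why: Twofold Appel bromination (alkoxyphosphonium formation, then SN2 by bromide) inverts C10 and C12 and converts the anti diol into the anti dibromide with both centers S.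

**Step 16**
Reactants: 21 (1S,3R,4S,6S,7S,9S)-4,6-dibromo-9-{2-[tert-butyl(diphenyl)silyl]oxyethyl}-3-ethyl-2,8-dioxabicyclo[5.2.1]decane
Product: 22 2-[(1S,3R,4S,6S,7S,9S)-4,6-dibromo-3-ethyl-2,8-dioxabicyclo[5.2.1]decan-9-yl]ethanol
Conditions: HF·pyridine, THF, 0 °C to rt
Reagents that add atoms: none
Why: Fluoride-mediated cleavage of the primary silyl ether under non-basic conditions that should spare the secondary bromides.

**Step 17**
Reactants: 22 2-[(1S,3R,4S,6S,7S,9S)-4,6-dibromo-3-ethyl-2,8-dioxabicyclo[5.2.1]decan-9-yl]ethanol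
Product: 23 2-[(1S,3R,4S,6S,7S,9S)-4,6-dibromo-3-ethyl-2,8-dioxabicyclo[5.2.1]decan-9-yl]acetaldehyde
Conditions: Dess–Martin periodinane, CH2Cl2, rt
Reagents that add atoms: none
Why: Dess–Martin oxidation gives the β-alkoxy aldehyde under neutral conditions, and it is used crude to avoid β-elimination.

**Step 18**
Reactants: 23 2-[(1S,3R,4S,6S,7S,9S)-4,6-dibromo-3-ethyl-2,8-dioxabicyclo[5.2.1]decan-9-yl]acetaldehyde
Product: 24 (1S,3R,4S,6S,7S,9S)-4,6-dibromo-3-ethyl-9-[(E)-3-iodoprop-2-enyl]-2,8-dioxabicyclo[5.2.1]decane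
Conditions: CrCl2, CHI3, THF, 0 °C
Reagents that add atoms: iodoform, IC(I)I
Why: Takai olefination, in which the geminal dichromium species from iodoform adds to the aldehyde and eliminates to the E-vinyl iodide, setting the C3=C4 geometry.

**Step 19**
Reactants: 24 (1S,3R,4S,6S,7S,9S)-4,6-dibromo-3-ethyl-9-[(E)-3-iodoprop-2-enyl]-2,8-dioxabicyclo[5.2.1]decane
Product: 25 trimethyl{(E)-5-[(1S,3R,4S,6S,7S,9S)-4,6-dibromo-3-ethyl-2,8-dioxabicyclo[5.2.1]decan-9-yl]pent-3-en-1-ynyl}silane
Conditions: Me3SiC≡CH, Pd(PPh3)4 (5 mol%), CuI (10 mol%), i-Pr2NH, THF, rt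
Reagents that add atoms: trimethylsilylacetylene, C#C[Si](C)(C)C
Why: Sonogashira coupling of the vinyl iodide proceeds with retention of the E geometry, and the secondary alkyl bromides should not undergo oxidative addition under these conditions.

**Step 20**
Reactants: 25 trimethyl{(E)-5-[(1S,3R,4S,6S,7S,9S)-4,6-dibromo-3-ethyl-2,8-dioxabicyclo[5.2.1]decan-9-yl]pent-3-en-1-ynyl}silane
Product: 26 (1S,3R,4S,6S,7S,9S)-4,6-dibromo-3-ethyl-9-[(E)-pent-2-en-4-ynyl]-2,8-dioxabicyclo[5.2.1]decane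
Conditions: K2CO3, MeOH, 0 °C
Reagents that add atoms: none
Why: Mild base-mediated methanolysis of the alkynyl–silicon bond should give the terminal alkyne and thus the target.

**Compound list**
1 | 1,5-dichloropentane-2,4-dione | ClCC(=O)CC(=O)CCl | starting material
2 | (2S,4S)-1,5-dichloropentane-2,4-diol | ClC[C@@H](O)C[C@H](O)CCl | intermediate
3 | (2S,4S)-1,2:4,5-diepoxypentane | C1O[C@H]1C[C@H]1CO1 | intermediate
4 | (3S,5S)-hepta-1,6-diene-3,5-diol | C=C[C@@H](O)C[C@H](O)C=C | intermediate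
5 | {[(2R,3S,5S)-3-hydroxy-5-vinyloxolan-2-yl]methyl}palladium chloride (CH2PdCl cis to the 3-hydroxyl and to the 5-vinyl group) | C=C[C@@H]1C[C@H](O)[C@H](C[Pd]Cl)O1 | intermediate
6 | {2-[(2S,3S,5S)-3-hydroxy-5-vinyloxolan-2-yl]acetyl}palladium chloride | C=C[C@@H]1C[C@H](O)[C@H](CC(=O)[Pd]Cl)O1 | intermediate
7 | (3aS,5S,6aS)-5-vinyltetrahydrofuro[3,2-b]furan-2(3H)-one | C=C[C@@H]1C[C@@H]2OC(=O)C[C@@H]2O1 | intermediate
8 | (2S,3S,5S)-2-(2-hydroxyethyl)-5-vinyloxolan-3-ol | C=C[C@@H]1C[C@H](O)[C@H](CCO)O1 | intermediate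
9 | (2S,3S,5S)-2-{2-[tert-butyl(diphenyl)silyl]oxyethyl}-5-vinyloxolan-3-ol | C=C[C@@H]1C[C@H](O)[C@H](CCO[Si](c2ccccc2)(c2ccccc2)C(C)(C)C)O1 | intermediate
10 | methyl (2S)-2-hydroxybutanoate | CC[C@H](O)C(=O)OC | starting material
11 | methyl (2S)-2-(trifluoromethylsulfonyloxy)butanoate | CC[C@H](OS(=O)(=O)C(F)(F)F)C(=O)OC | intermediate
12 | sodium (2S,3S,5S)-2-{2-[tert-butyl(diphenyl)silyl]oxyethyl}-5-vinyloxolan-3-olate | C=C[C@@H]1C[C@H]([O-])[C@H](CCO[Si](c2ccccc2)(c2ccccc2)C(C)(C)C)O1.[Na+] | intermediate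
13 | methyl (2R)-2-{[(2S,3S,5S)-2-{2-[tert-butyl(diphenyl)silyl]oxyethyl}-5-vinyloxolan-3-yl]oxy}butanoate | C=C[C@@H]1C[C@H](O[C@H](CC)C(=O)OC)[C@H](CCO[Si](c2ccccc2)(c2ccccc2)C(C)(C)C)O1 | intermediate
14 | methyl (2R)-2-{[(2S,3S,5S)-5-acetyl-2-{2-[tert-butyl(diphenyl)silyl]oxyethyl}oxolan-3-yl]oxy}butanoate | CC(=O)[C@@H]1C[C@H](O[C@H](CC)C(=O)OC)[C@H](CCO[Si](c2ccccc2)(c2ccccc2)C(C)(C)C)O1 | intermediate
15 | methyl (2R)-2-{[(2S,3S,5S)-5-{1-[tert-butyl(dimethyl)silyl]oxyvinyl}-2-{2-[tert-butyl(diphenyl)silyl]oxyethyl}oxolan-3-yl]oxy}butanoate | C=C(O[Si](C)(C)C(C)(C)C)[C@@H]1C[C@H](O[C@H](CC)C(=O)OC)[C@H](CCO[Si](c2ccccc2)(c2ccccc2)C(C)(C)C)O1 | intermediate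
16 | (2R)-2-{[(2S,3S,5S)-5-{1-[tert-butyl(dimethyl)silyl]oxyvinyl}-2-{2-[tert-butyl(diphenyl)silyl]oxyethyl}oxolan-3-yl]oxy}butanal | C=C(O[Si](C)(C)C(C)(C)C)[C@@H]1C[C@H](O[C@H](CC)C=O)[C@H](CCO[Si](c2ccccc2)(c2ccccc2)C(C)(C)C)O1 | intermediate
17 | (3R,4R)-4-{[(2S,3S,5S)-5-{1-[tert-butyl(dimethyl)silyl]oxyvinyl}-2-{2-[tert-butyl(diphenyl)silyl]oxyethyl}oxolan-3-yl]oxy}hex-1-en-3-ol | C=C(O[Si](C)(C)C(C)(C)C)[C@@H]1C[C@H](O[C@H](CC)[C@H](O)C=C)[C@H](CCO[Si](c2ccccc2)(c2ccccc2)C(C)(C)C)O1 | intermediate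
18 | (1S,3R,4R,7S,9S)-6-[tert-butyl(dimethyl)silyl]oxy-9-{2-[tert-butyl(diphenyl)silyl]oxyethyl}-3-ethyl-2,8-dioxabicyclo[5.2.1]dec-5-en-4-ol | CC(C)(C)[Si](c1ccccc1)(c1ccccc1)OCC[C@@H]1O[C@H]2C[C@@H]1O[C@H](CC)[C@H](O)/C=C2/O[Si](C)(C)C(C)(C)C | intermediate
19 | (1S,3R,4R,7S,9S)-9-{2-[tert-butyl(diphenyl)silyl]oxyethyl}-3-ethyl-4-hydroxy-2,8-dioxabicyclo[5.2.1]decan-6-one | CC(C)(C)[Si](c1ccccc1)(c1ccccc1)OCC[C@@H]1O[C@H]2C[C@@H]1O[C@H](CC)[C@H](O)CC2=O | intermediate
20 | (1S,3R,4R,6R,7S,9S)-9-{2-[tert-butyl(diphenyl)silyl]oxyethyl}-3-ethyl-2,8-dioxabicyclo[5.2.1]decane-4,6-diol | CC(C)(C)[Si](c1ccccc1)(c1ccccc1)OCC[C@@H]1O[C@H]2C[C@@H]1O[C@H](CC)[C@H](O)C[C@H]2O | intermediate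
21 | (1S,3R,4S,6S,7S,9S)-4,6-dibromo-9-{2-[tert-butyl(diphenyl)silyl]oxyethyl}-3-ethyl-2,8-dioxabicyclo[5.2.1]decane | CC(C)(C)[Si](c1ccccc1)(c1ccccc1)OCC[C@@H]1O[C@H]2C[C@@H]1O[C@H](CC)[C@@H](Br)C[C@@H]2Br | intermediate
22 | 2-[(1S,3R,4S,6S,7S,9S)-4,6-dibromo-3-ethyl-2,8-dioxabicyclo[5.2.1]decan-9-yl]ethanol | OCC[C@@H]1O[C@H]2C[C@@H]1O[C@H](CC)[C@@H](Br)C[C@@H]2Br | intermediate
23 | 2-[(1S,3R,4S,6S,7S,9S)-4,6-dibromo-3-ethyl-2,8-dioxabicyclo[5.2.1]decan-9-yl]acetaldehyde | O=CC[C@@H]1O[C@H]2C[C@@H]1O[C@H](CC)[C@@H](Br)C[C@@H]2Br | intermediate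
24 | (1S,3R,4S,6S,7S,9S)-4,6-dibromo-3-ethyl-9-[(E)-3-iodoprop-2-enyl]-2,8-dioxabicyclo[5.2.1]decane | I/C=C/C[C@@H]1O[C@H]2C[C@@H]1O[C@H](CC)[C@@H](Br)C[C@@H]2Br | intermediate
25 | trimethyl{(E)-5-[(1S,3R,4S,6S,7S,9S)-4,6-dibromo-3-ethyl-2,8-dioxabicyclo[5.2.1]decan-9-yl]pent-3-en-1-ynyl}silane | C[Si](C)(C)C#C/C=C/C[C@@H]1O[C@H]2C[C@@H]1O[C@H](CC)[C@@H](Br)C[C@@H]2Br | intermediate
26 | (1S,3R,4S,6S,7S,9S)-4,6-dibromo-3-ethyl-9-[(E)-pent-2-en-4-ynyl]-2,8-dioxabicyclo[5.2.1]decane (CNP0383022.2) | C#C/C=C/C[C@@H]1O[C@H]2C[C@@H]1O[C@H](CC)[C@@H](Br)C[C@@H]2Br | target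

**Step count and risks**
Total step count: 20. Longest linear sequence: 19 steps (steps 1–6 and 8–20); step 7 is a one-step side branch.

The three steps most likely to fail:

Step 13 (ring-closing metathesis). The ruthenium carbene formed at the allylic-alcohol vinyl group may react with a second molecule faster than with the hindered 1,1-disubstituted silyl enol ether, giving oligomers, or the allylic alcohol may isomerise to an ethyl ketone. The fallback sets out from aldehyde 16 and closes the other bond of the C10–C11–C12 unit, C11–C12, by an intramolecular Mukaiyama aldol addition (TiCl4, CH2Cl2, −78 °C, high dilution). The silyl enol ether carbon adds to the titanium-chelated α-alkoxy aldehyde on the face predicted by the Cram chelate model (again 12R), and aqueous work-up gives hydroxy ketone 19 directly. Vinyl addition and metathesis are then not needed, no compound outside the list is made (F0), and the route is rejoined at 19.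

Step 15 (double bromination). The alkoxyphosphonium ions may undergo E2 elimination toward C11 or be opened with participation of the neighbouring ring oxygens, or the second substitution may stall once the first bromide is in place. The fallback sets out from diol 20 and forms (1S,3R,4R,6R,7S,9S)-9-{2-[tert-butyl(diphenyl)silyl]oxyethyl}-3-ethyl-2,8-dioxabicyclo[5.2.1]decane-4,6-diyl bis(chloromethanesulfonate) F1 (ClCH2SO2Cl, pyridine, CH2Cl2, 0 °C). Both sulfonates are then displaced with LiBr in DMF at 50 °C, a Finkelstein-type SN2 on a small and very good leaving group, each with inversion, which rejoins the route at 21.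

Step 8 (etherification). The hindered C7 alkoxide may act as a base on triflate 11 (E2 to methyl but-2-enoate) or attack its ester carbonyl instead of C13. The fallback sets out from alcohol 9 and uses an electrophile that carries a carboxylate: NaH (3 equiv) and (S)-2-bromobutanoic acid in THF at 50 °C. The α-bromo carboxylate can neither be acylated nor easily eliminated, and SN2 with inversion gives (2R)-2-{[(2S,3S,5S)-2-{2-[tert-butyl(diphenyl)silyl]oxyethyl}-5-vinyloxolan-3-yl]oxy}butanoic acid F2. Esterification with Me3SiCHN2 in toluene/MeOH then rejoins the route at 13.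

**Further compounds**
F0 | step 13 | none | none
F1 | step 15 | (1S,3R,4R,6R,7S,9S)-9-{2-[tert-butyl(diphenyl)silyl]oxyethyl}-3-ethyl-2,8-dioxabicyclo[5.2.1]decane-4,6-diyl bis(chloromethanesulfonate) | CC(C)(C)[Si](c1ccccc1)(c1ccccc1)OCC[C@@H]1O[C@H]2C[C@@H]1O[C@H](CC)[C@H](OS(=O)(=O)CCl)C[C@H]2OS(=O)(=O)CCl
F2 | step 8 | (2R)-2-{[(2S,3S,5S)-2-{2-[tert-butyl(diphenyl)silyl]oxyethyl}-5-vinyloxolan-3-yl]oxy}butanoic acid | C=C[C@@H]1C[C@H](O[C@H](CC)C(=O)O)[C@H](CCO[Si](c2ccccc2)(c2ccccc2)C(C)(C)C)O1
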